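**Plan** (ring atoms: C1 carbonyl, C2 and C6 methyl-bearing, C3 methine, C4 quaternary, C5 side-chain carbon; pyranone numbered as a 4H-pyran-4-one with C2′ on C4)

- Retrosynthetic cuts, in order: C5–C7 (ring to side chain), pyranone C3′–C4′ and O1′–C6′, ring C5–C6, ring C4–C3.
- Enabling feature: C4 carries a methyl, pyranone C2′ (with C3′ and its methyl a latent propanoyl group) and ring C5 (a latent ester carbon), so it is the α-carbon of methyl 2-methyl-3-oxopentanoate. C3, C2 (+CH3), C1 and C6 (+CH3) form a 2-methylidene-3-oxopentyl unit, the allyl part of the Morita–Baylis–Hillman carbonate of pent-1-en-3-one.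
- Forward order: the two achiral pieces are joined at C4–C3, the carbocycle is closed at C5–C6 and the exocyclic alkene moved into the ring, and C5–O becomes a triflate.
- The pyranone is then built on the propanoyl group, the side chain (from propanal and (R)-but-3-yn-2-ol) is coupled last, and desilylation and oxidation finish the route.
- Stereochemistry: C4 by catalyst control in the allylic alkylation; the side-chain methyl centre by chirality transfer from (R)-but-3-yn-2-ol; the E alkene by syn hydroboration and stereoretentive coupling.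

Key step: step 3

Assumption: the catalyst in step 3 is defined as whichever of the two pseudoenantiomers gives the R configuration at the new centre of 6.

**Step 1**
Reactants: 1 pent-1-en-3-one; 2 formaldehyde
Product: 3 2-(hydroxymethyl)pent-1-en-3-one
Conditions: 37% aq. CH2O, DABCO (15 mol%), THF–H2O, rt
Reagents that add atoms: none
Why: Morita–Baylis–Hillman reaction, in which the amine adds to the vinyl ketone, the zwitterionic enolate is hydroxymethylated by formaldehyde and the amine is eliminated, a combination that is well established for alkyl vinyl ketones.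

**Step 2**
Reactants: 3 2-(hydroxymethyl)pent-1-en-3-one
Product: 4 tert-butyl (2-methylidene-3-oxopentyl) carbonate
Conditions: Boc2O, DMAP (5 mol%), CH2Cl2, 0 °C
Reagents that add atoms: di-tert-butyl dicarbonate, CC(C)(C)OC(=O)OC(=O)OC(C)(C)C
Why: DMAP-catalysed O-acylation of the primary allylic alcohol (carbonate formation), the usual activation of Morita–Baylis–Hillman alcohols for Lewis-base substitution.

**Step 3**
Reactants: 5 methyl 2-methyl-3-oxopentanoate (racemic); 4 tert-butyl (2-methylidene-3-oxopentyl) carbonate (1.2 equiv)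
Product: 6 methyl (2R)-2-methyl-2-(2-methylidene-3-oxopentyl)-3-oxopentanoate
Conditions: hydroquinine or hydroquinidine 1,4-phthalazinediyl diether, (DHQ)2PHAL or (DHQD)2PHAL (10 mol%, the one that delivers (R)-6), toluene, 0 °C
Reagents that add atoms: none
Why: Lewis-base-catalysed asymmetric allylic alkylation of a Morita–Baylis–Hillman carbonate: the quinuclidine nitrogen adds to the enone methylene and expels tert-butyl carbonate (SN2′), which loses CO2 to tert-butoxide; this deprotonates 5, and the ketoester enolate, ion-paired with the chiral allylammonium, attacks the new methylene terminus in a second SN2′ step that forms C4–C3 and frees the amine. The closest precedent is the cinchona-amine-catalysed alkylation of prochiral α-substituted β-ketoesters and related 1,3-dicarbonyl donors with such carbonates. No ring is closed. The quaternary centre (R in 6) should be set by enantiofacial discrimination of the tetrasubstituted enolate inside the chiral ion pair held in the phthalazine cleft of the catalyst. The step needs C- over O-alkylation and a single enolate geometry; the soft allylammonium electrophile secures the first, and the internally chelated Z enolate of the 2-methyl-3-oxo ester, kept in a non-polar solvent at low temperature, the second. Racemic background alkylation should be small because base is generated only after the catalyst has engaged the carbonate.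

**Step 4**
Reactants: 6 methyl (2R)-2-methyl-2-(2-methylidene-3-oxopentyl)-3-oxopentanoate
Product: 8 (4S)-3-hydroxy-2,4-dimethyl-6-methylidene-4-propanoylcyclohex-2-en-1-one, via dilithium bis-enolate 7 (not isolated)
Conditions: LiN(SiMe3)2 (3 equiv), THF, −78 → 0 °C; then 1 M HCl
Reagents that add atoms: none
Why: Dieckmann-type intramolecular Claisen condensation in which excess amide base holds both ethyl ketones as enolates (7), so that neither ketone can serve as an aldol acceptor and the enone is no longer a Michael acceptor, leaving 6-exo-trig attack of the cross-conjugated enolate carbon C6 on the methyl ester as the productive path, driven by formation of the stabilised dione enolate; the quaternary centre is not touched.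

**Step 5**
Reactants: 8 (4S)-3-hydroxy-2,4-dimethyl-6-methylidene-4-propanoylcyclohex-2-en-1-one
Product: 9 (4S)-3-hydroxy-2,4,6-trimethyl-4-propanoylcyclohexa-2,5-dien-1-one
Conditions: RhCl3·3H2O (5 mol%), EtOH–H2O (10:1), 80 °C
Reagents that add atoms: none
Why: Rhodium-catalysed alkene isomerisation (hydride addition–elimination) of an α-methylene ketone into the ring, driven here by formation of the trisubstituted, cross-conjugated dienone; C4 is quaternary, so it can neither epimerise nor allow aromatisation.

**Step 6**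
Reactants: 9 (4S)-3-hydroxy-2,4,6-trimethyl-4-propanoylcyclohexa-2,5-dien-1-one
Product: 10 (6S)-2,4,6-trimethyl-3-oxo-6-propanoylcyclohexa-1,4-dien-1-yl trifluoromethanesulfonate
Conditions: Tf2O (1.05 equiv), iPr2NEt, CH2Cl2, −78 °C
Reagents that add atoms: trifluoromethanesulfonic anhydride, O=S(=O)(OS(=O)(=O)C(F)(F)F)C(F)(F)F
Why: Enol triflate formation from a cyclic 1,3-dione, expected at the C5 oxygen because that oxygen is the enolate terminus of the cross-conjugated dienone resonance form and leads to the more stable 2,5-dienone, whereas the C1 oxygen lies between two coplanar methyl-bearing sp2 carbons.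

**Step 7**
Reactants: 11 2-methylpropanedioic acid (methylmalonic acid)
Product: 12 2-methylpropanedioyl dichloride (methylmalonyl dichloride)
Conditions: SOCl2, 60 °C; distillation
Reagents that add atoms: thionyl chloride, O=S(Cl)Cl
Why: Acyl chloride formation from the diacid with thionyl chloride, the standard preparation of malonyl dichlorides.

**Step 8**
Reactants: 10 (6S)-2,4,6-trimethyl-3-oxo-6-propanoylcyclohexa-1,4-dien-1-yl trifluoromethanesulfonate; 12 2-methylpropanedioyl dichloride
Product: 14 (6R)-6-(4-hydroxy-3,5-dimethyl-2-oxo-2H-pyran-6-yl)-2,4,6-trimethyl-3-oxocyclohexa-1,4-dien-1-yl trifluoromethanesulfonate, via trimethylsilyl enol ether 13 (not isolated)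
Conditions: Me3SiOTf, iPr2NEt, CH2Cl2, 0 °C; pentane, filtration, evaporation; then 12, Et2O, −78 °C → rt
Reagents that add atoms: none
Why: Soft enolisation of the only enolisable ketone gives silyl enol ether 13, which is C-acylated by the malonyl dichloride and then closes by O-acylation to the 4-hydroxy-2-pyranone (the known pyranone annulation of silyl enol ethers with malonyl dichlorides), under non-basic conditions that the vinylogous triflate should tolerate.

**Step 9**
Reactants: 14 (6R)-6-(4-hydroxy-3,5-dimethyl-2-oxo-2H-pyran-6-yl)-2,4,6-trimethyl-3-oxocyclohexa-1,4-dien-1-yl trifluoromethanesulfonate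
Product: 15 (6R)-6-(6-methoxy-3,5-dimethyl-4-oxo-4H-pyran-2-yl)-2,4,6-trimethyl-3-oxocyclohexa-1,4-dien-1-yl trifluoromethanesulfonate
Conditions: MeOTf, 2,6-di-tert-butyl-4-methylpyridine, CH2Cl2, 0 °C → rt
Reagents that add atoms: methyl trifluoromethanesulfonate, COS(=O)(=O)C(F)(F)F
Why: O-Methylation of a 4-hydroxy-2-pyranone with a hard methylating agent takes place at the lactone carbonyl oxygen and, after loss of a proton, gives the 2-methoxy-4-pyranone, the usual entry to α-methoxy-γ-pyrones.

**Step 10**
Reactants: 16 (R)-but-3-yn-2-ol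
Product: 17 (R)-but-3-yn-2-yl methanesulfonate
Conditions: MsCl, Et3N, CH2Cl2, −78 °C
Reagents that add atoms: methanesulfonyl chloride, CS(=O)(=O)Cl
Why: Sulfonylation of the secondary propargylic alcohol at oxygen, which leaves the carbinol configuration unchanged.

**Step 11**
Reactants: 17 (R)-but-3-yn-2-yl methanesulfonate; 18 propanal
Product: 20 (3R,4S)-4-methylhex-5-yn-3-ol, via allenylzinc intermediate 19 (not isolated)
Conditions: Pd(OAc)2 (5 mol%), PPh3 (5 mol%), Et2Zn (3 equiv), THF, −78 → −20 °C
Reagents that add atoms: none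
Why: Marshall propargylation, in which zerovalent palladium opens the mesylate by anti SN2′ attack, transmetalation gives the configurationally defined allenylzinc 19, and this adds to propanal through a cyclic SE2′ transition state, so that the (R)-mesylate should give the anti alcohol with the 4S methyl centre (net inversion at the former carbinol carbon).

**Step 12**
Reactants: 20 (3R,4S)-4-methylhex-5-yn-3-ol
Product: 21 tert-butyl(dimethyl){[(3R,4S)-4-methylhex-5-yn-3-yl]oxy}silane
Conditions: TBSCl, imidazole, DMF, rt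
Reagents that add atoms: tert-butyl(chloro)dimethylsilane, CC(C)(C)[Si](C)(C)Cl
Why: Imidazole-promoted silyl ether formation at the secondary alcohol, which masks it for the organolithium and coupling steps.

**Step 13**
Reactants: 21 tert-butyl(dimethyl){[(3R,4S)-4-methylhex-5-yn-3-yl]oxy}silane
Product: 23 tert-butyl(dimethyl){[(3R,4S)-4-methylhept-5-yn-3-yl]oxy}silane, via lithium acetylide 22 (not isolated)
Conditions: n-BuLi, THF, −78 °C; then MeI, −78 °C → rt
Reagents that add atoms: iodomethane, CI
Why: Deprotonation of the terminal alkyne and SN2 methylation of the lithium acetylide 22, with the silyl ether and both stereocentres untouched.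

**Step 14**
Reactants: 23 tert-butyl(dimethyl){[(3R,4S)-4-methylhept-5-yn-3-yl]oxy}silane
Product: 24 tert-butyl(dimethyl){[(3R,4S,5Z)-4-methyl-6-(4,4,5,5-tetramethyl-1,3,2-dioxaborolan-2-yl)hept-5-en-3-yl]oxy}silane
Conditions: pinacolborane, Cp2Zr(H)Cl (10 mol%), Et3N (10 mol%), neat, 60 °C
Reagents that add atoms: pinacolborane, CC1(C)OBOC1(C)C
Why: Zirconocene-hydride-catalysed syn hydroboration of the internal alkyne, which should place boron on the methyl-bearing carbon, away from the branched substituent, and so give the alkenylboronate with H and B cis.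

**Step 15**
Reactants: 15 (6R)-6-(6-methoxy-3,5-dimethyl-4-oxo-4H-pyran-2-yl)-2,4,6-trimethyl-3-oxocyclohexa-1,4-dien-1-yl trifluoromethanesulfonate; 24 the alkenylboronate
Product: 25 (4S)-3-[(2E,4S,5R)-5-{[tert-butyl(dimethyl)silyl]oxy}-4-methylhept-2-en-2-yl]-4-(6-methoxy-3,5-dimethyl-4-oxo-4H-pyran-2-yl)-2,4,6-trimethylcyclohexa-2,5-dien-1-one
Conditions: Pd(OAc)2 (10 mol%), SPhos (20 mol%), K3PO4, THF–H2O (10:1), 40 °C
Reagents that add atoms: none
Why: Suzuki–Miyaura coupling of the vinylogous acyl triflate with the alkenylboronate (oxidative addition to zerovalent palladium, base-assisted transmetalation, reductive elimination) with retention of alkene geometry, the bulky electron-rich biaryl phosphine being chosen because both partners are hindered.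

**Step 16**
Reactants: 25 the coupled silyl ether
Product: 26 (4S)-3-[(2E,4S,5R)-5-hydroxy-4-methylhept-2-en-2-yl]-4-(6-methoxy-3,5-dimethyl-4-oxo-4H-pyran-2-yl)-2,4,6-trimethylcyclohexa-2,5-dien-1-one
Conditions: HF·pyridine, pyridine, THF, 0 °C → rt
Reagents that add atoms: none
Why: Fluoride-mediated silyl ether cleavage under buffered, weakly acidic conditions that should leave the methoxypyranone, the dienone and both stereocentres intact.

**Step 17**
Reactants: 26 the secondary alcohol
Product: 27 (4S)-4-(6-methoxy-3,5-dimethyl-4-oxo-4H-pyran-2-yl)-2,4,6-trimethyl-3-[(2E,4S)-4-methyl-5-oxohept-2-en-2-yl]cyclohexa-2,5-dien-1-one (CNP0276209.1)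
Conditions: Dess–Martin periodinane, NaHCO3, CH2Cl2, 0 °C
Reagents that add atoms: none
Why: Dess–Martin oxidation of the secondary alcohol under buffered, non-basic conditions should give the ketone without epimerising the adjacent allylic stereocentre or moving the β,γ-alkene into conjugation.

**Compound list**

1 | pent-1-en-3-one | CCC(=O)C=C | starting material
2 | formaldehyde | C=O | starting material
3 | 2-(hydroxymethyl)pent-1-en-3-one | CCC(=O)C(=C)CO | intermediate
4 | tert-butyl (2-methylidene-3-oxopentyl) carbonate | CCC(=O)C(=C)COC(=O)OC(C)(C)C | intermediate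
5 | methyl 2-methyl-3-oxopentanoate (racemic) | CCC(=O)C(C)C(=O)OC | starting material
6 | methyl (2R)-2-methyl-2-(2-methylidene-3-oxopentyl)-3-oxopentanoate | CCC(=O)C(=C)C[C@@](C)(C(=O)OC)C(=O)CC | intermediate
7 | dilithium bis-enolate of 6 (both ethyl ketones as Z lithium enolates) | C/C=C(\O[Li])C(=C)C[C@@](C)(C(=O)OC)/C(O[Li])=C/C | intermediate
8 | (4S)-3-hydroxy-2,4-dimethyl-6-methylidene-4-propanoylcyclohex-2-en-1-one | OC1=C(C)C(=O)C(=C)C[C@]1(C)C(=O)CC | intermediate
9 | (4S)-3-hydroxy-2,4,6-trimethyl-4-propanoylcyclohexa-2,5-dien-1-one | OC1=C(C)C(=O)C(C)=C[C@]1(C)C(=O)CC | intermediate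
10 | (6S)-2,4,6-trimethyl-3-oxo-6-propanoylcyclohexa-1,4-dien-1-yl trifluoromethanesulfonate | O=S(=O)(OC1=C(C)C(=O)C(C)=C[C@]1(C)C(=O)CC)C(F)(F)F | intermediate
11 | 2-methylpropanedioic acid | CC(C(=O)O)C(=O)O | starting material
12 | 2-methylpropanedioyl dichloride | CC(C(=O)Cl)C(=O)Cl | intermediate
13 | (6R)-2,4,6-trimethyl-3-oxo-6-[(1Z)-1-(trimethylsilyloxy)prop-1-en-1-yl]cyclohexa-1,4-dien-1-yl trifluoromethanesulfonate | O=S(=O)(OC1=C(C)C(=O)C(C)=C[C@]1(C)/C(O[Si](C)(C)C)=C/C)C(F)(F)F | intermediate
14 | (6R)-6-(4-hydroxy-3,5-dimethyl-2-oxo-2H-pyran-6-yl)-2,4,6-trimethyl-3-oxocyclohexa-1,4-dien-1-yl trifluoromethanesulfonate | O=S(=O)(OC1=C(C)C(=O)C(C)=C[C@]1(C)C2=C(C)C(O)=C(C)C(=O)O2)C(F)(F)F | intermediate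
15 | (6R)-6-(6-methoxy-3,5-dimethyl-4-oxo-4H-pyran-2-yl)-2,4,6-trimethyl-3-oxocyclohexa-1,4-dien-1-yl trifluoromethanesulfonate | O=S(=O)(OC1=C(C)C(=O)C(C)=C[C@]1(C)C2=C(C)C(=O)C(C)=C(OC)O2)C(F)(F)F | intermediate
16 | (R)-but-3-yn-2-ol | C[C@@H](O)C#C | starting material
17 | (R)-but-3-yn-2-yl methanesulfonate | C[C@@H](OS(C)(=O)=O)C#C | intermediate
18 | propanal | CCC=O | starting material
19 | (P)-buta-1,2-dien-1-yl(ethyl)zinc | CC[Zn]C([H])=[C@@]=C([H])C | intermediate
20 | (3R,4S)-4-methylhex-5-yn-3-ol | CC[C@@H](O)[C@@H](C)C#C | intermediate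
21 | tert-butyl(dimethyl){[(3R,4S)-4-methylhex-5-yn-3-yl]oxy}silane | CC[C@@H](O[Si](C)(C)C(C)(C)C)[C@@H](C)C#C | intermediate
22 | {(3S,4R)-4-[tert-butyl(dimethyl)silyloxy]-3-methylhex-1-yn-1-yl}lithium | CC[C@@H](O[Si](C)(C)C(C)(C)C)[C@@H](C)C#C[Li] | intermediate
23 | tert-butyl(dimethyl){[(3R,4S)-4-methylhept-5-yn-3-yl]oxy}silane | CC[C@@H](O[Si](C)(C)C(C)(C)C)[C@@H](C)C#CC | intermediate
24 | tert-butyl(dimethyl){[(3R,4S,5Z)-4-methyl-6-(4,4,5,5-tetramethyl-1,3,2-dioxaborolan-2-yl)hept-5-en-3-yl]oxy}silane | CC[C@@H](O[Si](C)(C)C(C)(C)C)[C@@H](C)/C=C(\C)B1OC(C)(C)C(C)(C)O1 | intermediate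
25 | (4S)-3-[(2E,4S,5R)-5-{[tert-butyl(dimethyl)silyl]oxy}-4-methylhept-2-en-2-yl]-4-(6-methoxy-3,5-dimethyl-4-oxo-4H-pyran-2-yl)-2,4,6-trimethylcyclohexa-2,5-dien-1-one | CC[C@@H](O[Si](C)(C)C(C)(C)C)[C@@H](C)/C=C(\C)C1=C(C)C(=O)C(C)=C[C@]1(C)C2=C(C)C(=O)C(C)=C(OC)O2 | intermediate
26 | (4S)-3-[(2E,4S,5R)-5-hydroxy-4-methylhept-2-en-2-yl]-4-(6-methoxy-3,5-dimethyl-4-oxo-4H-pyran-2-yl)-2,4,6-trimethylcyclohexa-2,5-dien-1-one | CC[C@@H](O)[C@@H](C)/C=C(\C)C1=C(C)C(=O)C(C)=C[C@]1(C)C2=C(C)C(=O)C(C)=C(OC)O2 | intermediate
27 | (4S)-4-(6-methoxy-3,5-dimethyl-4-oxo-4H-pyran-2-yl)-2,4,6-trimethyl-3-[(2E,4S)-4-methyl-5-oxohept-2-en-2-yl]cyclohexa-2,5-dien-1-one | CCC(=O)[C@@H](C)/C=C(\C)C1=C(C)C(=O)C(C)=C[C@]1(C)c1oc(OC)c(C)c(=O)c1C | target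

**Step count and risks**

Total steps: 17. Longest linear sequence: 11 steps (steps 1–6, 8, 9, 15–17, from pent-1-en-3-one).

**Step 6, sulfonylation at the wrong enolate oxygen.** Steric approach control by the quaternary carbon could override the electronic preference and put the triflate on the C1 oxygen, which would send the side chain to the wrong ring carbon. The fallback sets out from 9 and returns at 25; it uses the same steric bias constructively in a Stork–Danheiser transposition.
- O-Methylation of 9 at the C1 oxygen (Me2SO4, K2CO3, acetone) would give (6R)-3-methoxy-2,4,6-trimethyl-6-propanoylcyclohexa-2,4-dien-1-one F1.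
- Its propanoyl ketone is masked in situ as the lithium enolate F2 (LiN(iPr)2, THF, −78 °C).
- Boronate 24 is converted with retention into the vinyl iodide F3 (NaOH, I2, THF–H2O), and iodine–lithium exchange (t-BuLi, −78 °C) gives the alkenyllithium F4.
- F4 is added, with CeCl3, to the ring carbonyl of F2 to give the tertiary carbinol F5.
- Aqueous acid then ionises the carbinol, water enters at C1 and methanol is lost, giving the C5-alkenylated dienone F6.
- The pyranone is built on F6 as in steps 8 and 9, through the silyl enol ether F7 and the hydroxypyranone F8, whose methylation with MeOTf gives 25.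

**Step 4, diversion of the enolates before Claisen closure.** The enolates could be captured by the other electrophilic sites (conjugate addition to the α-methylene ketone, aldol closure onto the propanoyl ketone), or the enone could oligomerise. The fallback sets out from 6 and returns at 9; the reactive alkene is removed before ring closure and the unsaturation restored afterwards.
- Hydrogenation of the 1,1-disubstituted enone alkene (H2, palladium on carbon, EtOAc) would give the saturated keto ester F9 as a mixture of epimers at the new methine.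
- Claisen closure under equilibrating conditions (KOtBu, THF, 0 °C), where aldol adducts revert and only the dione enolate accumulates, would give the saturated dione F10.
- Dehydrogenation with DDQ (1,4-dioxane, 80 °C) introduces the C2=C3 bond and gives 9 directly, so that step 5 is not needed.

**Step 3, poor enantiofacial discrimination of the acyclic enolate.** Mixed enolate geometries in the ion pair, or conjugate addition of the donor to the enone of the product, could erode selectivity or yield. The fallback sets out from 5 (with 3) and returns at 6; auxiliary control replaces catalysis.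
- Condensation of 5 with tert-butyl valinate (one enantiomer, chosen together with the donor additive so that the pair delivers (R)-6; cat. TsOH, toluene, removal of water) would give the Z-enamino ester F11.
- Deprotonation (LiN(iPr)2, toluene, −78 °C) gives the chelated lithium aza-enolate F12.
- F12 is alkylated by 2-(bromomethyl)pent-1-en-3-one F13 (from 3 with PBr3, Et2O, 0 °C) to the imine F14. The face is chosen through the donor additive (HMPA in toluene versus THF), a switch that is established for this auxiliary.
- Mild aqueous acid then releases 6 and the recoverable amino ester.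

**Further compounds**

F1 | step 6 | (6R)-3-methoxy-2,4,6-trimethyl-6-propanoylcyclohexa-2,4-dien-1-one | COC1=C(C)C(=O)[C@@](C)(C(=O)CC)C=C1C
F2 | step 6 | lithium Z-enolate of the propanoyl group of F1 | COC1=C(C)C(=O)[C@@](C)(/C(O[Li])=C/C)C=C1C
F3 | step 6 | tert-butyl{[(3R,4S,5E)-6-iodo-4-methylhept-5-en-3-yl]oxy}dimethylsilane | CC[C@@H](O[Si](C)(C)C(C)(C)C)[C@@H](C)/C=C(\C)I
F4 | step 6 | {(2Z,4S,5R)-5-[tert-butyl(dimethyl)silyloxy]-4-methylhept-2-en-2-yl}lithium | CC[C@@H](O[Si](C)(C)C(C)(C)C)[C@@H](C)/C=C(\C)[Li]
F5 | step 6 | tertiary carbinol from 1,2-addition of F4 to the ring carbonyl of F2 (shown protonated; carbinol carbon unassigned) | CC[C@@H](O[Si](C)(C)C(C)(C)C)[C@@H](C)/C=C(\C)C1(O)C(C)=C(OC)C(C)=C[C@]1(C)C(=O)CC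
F6 | step 6 | (4S)-3-[(2E,4S,5R)-5-{[tert-butyl(dimethyl)silyl]oxy}-4-methylhept-2-en-2-yl]-2,4,6-trimethyl-4-propanoylcyclohexa-2,5-dien-1-one | CC[C@@H](O[Si](C)(C)C(C)(C)C)[C@@H](C)/C=C(\C)C1=C(C)C(=O)C(C)=C[C@]1(C)C(=O)CC
F7 | step 6 | (4S)-3-[(2E,4S,5R)-5-{[tert-butyl(dimethyl)silyl]oxy}-4-methylhept-2-en-2-yl]-2,4,6-trimethyl-4-[(1Z)-1-(trimethylsilyloxy)prop-1-en-1-yl]cyclohexa-2,5-dien-1-one | CC[C@@H](O[Si](C)(C)C(C)(C)C)[C@@H](C)/C=C(\C)C1=C(C)C(=O)C(C)=C[C@]1(C)/C(O[Si](C)(C)C)=C/C
F8 | step 6 | (4S)-3-[(2E,4S,5R)-5-{[tert-butyl(dimethyl)silyl]oxy}-4-methylhept-2-en-2-yl]-4-(4-hydroxy-3,5-dimethyl-2-oxo-2H-pyran-6-yl)-2,4,6-trimethylcyclohexa-2,5-dien-1-one | CC[C@@H](O[Si](C)(C)C(C)(C)C)[C@@H](C)/C=C(\C)C1=C(C)C(=O)C(C)=C[C@]1(C)C2=C(C)C(O)=C(C)C(=O)O2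
F9 | step 4 | methyl (2R)-2-methyl-2-(2-methyl-3-oxopentyl)-3-oxopentanoate (epimers at the side-chain methine) | CCC(=O)C(C)C[C@@](C)(C(=O)OC)C(=O)CC
F10 | step 4 | (4S)-3-hydroxy-2,4,6-trimethyl-4-propanoylcyclohex-2-en-1-one (epimers at C6) | OC1=C(C)C(=O)C(C)C[C@]1(C)C(=O)CC
F11 | step 3 | methyl (2Z)-3-[(1-tert-butoxy-3-methyl-1-oxobutan-2-yl)amino]-2-methylpent-2-enoate (structures F11, F12 and F14 do not show the hand of the valinate) | CC/C(NC(C(C)C)C(=O)OC(C)(C)C)=C(\C)C(=O)OC
F12 | step 3 | N-lithio derivative (lithium aza-enolate) of F11 | CC/C(N([Li])C(C(C)C)C(=O)OC(C)(C)C)=C(\C)C(=O)OC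
F13 | step 3 | 2-(bromomethyl)pent-1-en-3-one | CCC(=O)C(=C)CBr
F14 | step 3 | methyl (2R)-3-[(1-tert-butoxy-3-methyl-1-oxobutan-2-yl)imino]-2-methyl-2-(2-methylidene-3-oxopentyl)pentanoate | CCC(=O)C(=C)C[C@@](C)(C(=O)OC)C(CC)=NC(C(C)C)C(=O)OC(C)(C)C
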